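The readings come from a simulation with constants of no real substance; noise was put on by code.

- No rate constant comes with these flasks, so I read one from the readings and freeze it, then carry it to larch.

| flask | starting material | coupling partner | time |
|---|---|---|---|
| maple | 0.400 M | 0.400 M |  |
| birch | 0.400 M | 1.20 M |  |
| cedar | 0.600 M | 0.400 M |  |
| larch | 0.980 M | 0.400 M | 15 min |

| run | time / min | [target] / M |
|---|---|---|
| maple run | 0.60 | 0.0241 |
| maple run | 1.3 | 0.0554 |
| maple run | 3.0 | 0.1141 |
| maple run | 6.7 | 0.2040 |
| maple run | 15 | 0.3009 |
| birch run | 0.60 | 0.0431 |
| birch run | 1.3 | 0.0939 |
| birch run | 3.0 | 0.1913 |
| birch run | 6.7 | 0.3061 |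
| birch run | 15 | 0.3874 |
| cedar run | 0.60 | 0.0371 |
| cedar run | 1.3 | 0.0707 |
| cedar run | 3.0 | 0.1464 |
| cedar run | 6.7 | 0.2628 |
| cedar run | 15 | 0.3699 |

(standard deviation of a reading: 0.002 M)

* reaction order in [coupling partner] at the outset, round the charge of the maple run, defined at two percent of the starting material turned into target
* reaction order in [starting material] at the outset, round the charge of the maple run, defined at two percent of the starting material turned into target (one fixed amount of target, the same in the runs compared)
* target in the larch run at 15 min, as a share of the starting material charged

- Overall: starting material + coupling partner -> target.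
- Constant volume, constant temperature.
- What is held in complexes is read along with the free species.
- "The second partner" is coupling partner.
- An order is taken over about fifteen percent of the charge, up and down.

- In cedar the coupling partner is the limiting reagent, charged below the starting material, and the target reading at 15 min gives 0.172 min⁻¹ for κ, the pseudo-first-order constant: the logarithm of the limiting charge over what is left of it, divided by the time.
- Cedar's κ reads 0.160 min⁻¹ at 6.7 min, close to the later reading, so I freeze it.
- Larch has a ceiling: its coupling partner allows 40.8 % of the starting material charged. With cedar's κ unchanged, larch reaches 37.7 % at 15 min.
- The weak link is that frozen κ, since larch charges more starting material than cedar.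
- To reforge it I compare cedar with maple at 3.0 min, which gives a rough exponent in starting material of 0.615. Birch against maple at that time gives 0.470 in coupling partner, an average over a factor 3.00.
- Scaling by the charges lifts larch's κ to 0.233 min⁻¹, and I commit to 39.6 % for larch.
- The forecast gives 0.65 and 0.67 for the orders in coupling partner and starting material, and 38.2 % for larch, below my number, on the view “This looks like a saturable catalyst”.
- The flask gives 0.56 and 0.71 for those orders, and 40.5 % for larch.

    starting material + coupling partner ⇌ intermediate, settled at all times (2.550 L mol⁻¹)
    starting material + coupling partner → target (2.760 L mol⁻¹ min⁻¹)
    2 coupling partner ⇌ idle reagent dimer, settled at all times (22.10 L mol⁻¹)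
    2 starting material ⇌ idle substrate dimer, settled at all times (1.550 L mol⁻¹)

- Larch's result leaves 0.00320 M of coupling partner, bound forms counted, so κ there reads 0.322 min⁻¹. In birch the starting material is the limiting reagent, charged below the coupling partner, κ reads 0.231 min⁻¹ from the target reading at 15 min, and ln(2)/κ gives 3.00 min against the 3.26 min that the birch run takes to turn half of its starting material into target. The forecast parts from the flask on the order in coupling partner, 0.65 against 0.56: at maple's charge the binding into idle reagent dimer holds the order down, and without that binding it stands at 0.83.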